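**Retrosynthesis**
- The target (E)-chalcone comes from a final Claisen–Schmidt condensation of acetophenone **10** with 4-hydroxybenzaldehyde (**9**). The same step removes the aryl silyl group.
- **10** is made in the key step. The acylphloroglucinol **8** and **9** form an o-quinone methide, which is a transiently dearomatised A-ring. The chiral (E)-alkenyl-Bpin **7** then adds to it enantioselectively, setting C7 as the diarylallyl stereocentre.
- **7** comes from cross-metathesis of homoallylic alcohol **5** with vinyl-Bpin. **5** comes from Brown allylation of aldehyde **3**, which sets C3. **3** comes from the cheap phloretate ester **1**.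
- No new rings are built; all rings are existing arenes.

Assumptions: (i) **8** is purchased; (ii) alkylation occurs mainly at C3′, which lies between the two OH groups and para to OMe, with the minor C5′ isomer removed by chromatography; (iii) the allylborane and biphenol enantiomers are assigned from the usual face-selectivity models and are confirmed by Mosher ester and chiral HPLC.

---

**Step 1**
Reactants: **1**, methyl 3-(4-hydroxyphenyl)propanoate
Product: **2**, methyl 3-(4-TBSO-phenyl)propanoate
Conditions: TBSCl (1.1 equiv), imidazole (2 equiv), DMF, rt, 3 h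
Reagents that add atoms: TBSCl, CC(C)(C)[Si](C)(C)Cl
Why: Chemoselective O-silylation of the phenol masks it for the borane and metathesis steps; no stereocentre is involved.

**Step 2**
Reactants: **2**
Product: **3**, 3-(4-TBSO-phenyl)propanal
Conditions: DIBAL-H (1.1 equiv), toluene, –78 °C, 1 h; Rochelle salt work-up
Reagents that add atoms: none
Why: Partial ester reduction stops at the aldehyde because the tetrahedral aluminate is stable at –78 °C; the aryl TBS ether survives.

**Step 3**
Reactants: **3**; **4**, (+)-B-allyldiisopinocampheylborane (Ipc from (–)-α-pinene)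
Product: **5**, (S)-1-(4-TBSO-phenyl)hex-5-en-3-ol
Conditions: Et2O, –78 °C, 3 h; then MeOH, pH 7 buffer, 30% H2O2, rt
Reagents that add atoms: none (the allyl group comes from reactant **4**)
Why: Brown asymmetric allylation proceeds through a Zimmerman–Traxler chair transition state, and the reagent's pinane chirality sets the (S) carbinol (C3). The neutral peroxide work-up protects the aryl silyl ether.

**Step 4**
Reactants: **5**; **6**, vinylboronic acid pinacol ester
Product: **7**, (S,E)-1-(4-TBSO-phenyl)-6-(Bpin)hex-5-en-3-ol
Conditions: Grubbs II (5 mol%), CH2Cl2, 40 °C, 12 h (**6**, 3 equiv)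
Reagents that add atoms: none (the vinyl-Bpin carbon comes from reactant **6**)
Why: Olefin cross-metathesis with loss of ethylene gives the E-alkenylboronate; the free homoallylic OH and the stereocentre are untouched.

**Step 5 (key step)**
Reactants: **8**, 2′,4′-dihydroxy-6′-methoxyacetophenone (2 equiv); **9**, 4-hydroxybenzaldehyde (1.5 equiv); **7** (1 equiv, limiting)
Product: **10**, 1-{2,4-dihydroxy-3-[(R,E)-1-(4-hydroxyphenyl)-4-hydroxy-6-(4-TBSO-phenyl)hex-1-enyl…]-6-methoxyphenyl}ethanone, i.e. the C7 diarylallyl acetophenone with the (3S) carbinol
Conditions: (S)-3,3′-Br2-BINOL (20 mol%), 4 Å MS, toluene, 50 °C, 48 h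
Reagents that add atoms: none (catalyst is not incorporated)
Why: Proposed new method: the phenol OH of **8** and the aldehyde are brought together on boron, as in boron-templated ortho-hydroxyalkylation. Ionisation of the resulting 3′-(α-hydroxybenzyl)phenol gives an o-quinone methide, so the A-ring is transiently dearomatised. The chiral biphenol–alkenylboronate then transfers its alkenyl group through a closed phenoxide–B ate transition state to one face of the quinone methide, and rearomatisation sets (R)-C7. The closest known reactions are the biphenol-catalysed alkenylation of o-quinone methides and the Petasis borono-Friedel–Crafts coupling. The remote (S)-C3 carbinol should not compete with the catalyst; its free OH can add to the o-QM only reversibly.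

**Step 6**
Reactants: **10**; **9** (2 equiv)
Product: **11**, epicalyxin B
Conditions: KOH (10 equiv), EtOH/H2O (1:1), rt → 50 °C, 36 h; then cold 1 M HCl to pH 4
Reagents that add atoms: none (the aldehyde carbon comes from reactant **9**)
Why: Claisen–Schmidt aldol condensation and E1cB dehydration give the thermodynamic (E)-chalcone. Excess KOH also cleaves the aryl TBS ether in situ. The C3 and C7 stereocentres are non-acidic under these conditions, and brief mild acidification avoids flavanone or dihydrobenzofuran cyclisation.

---

**Compound list**

| # | Name | SMILES | Role |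
|---|------|--------|------|
| 1 | methyl 3-(4-hydroxyphenyl)propanoate | COC(=O)CCc1ccc(O)cc1 | starting material |
| 2 | methyl 3-(4-TBSO-phenyl)propanoate | COC(=O)CCc1ccc(O[Si](C)(C)C(C)(C)C)cc1 | intermediate |
| 3 | 3-(4-TBSO-phenyl)propanal | O=CCCc1ccc(O[Si](C)(C)C(C)(C)C)cc1 | intermediate |
| 4 | (+)-B-allyldiisopinocampheylborane (Ipc from (–)-α-pinene; pinane stereodescriptors given by the name, omitted in the SMILES) | C=CCB(C1CC2CC(C1C)C2(C)C)C1CC2CC(C1C)C2(C)C | starting material |
| 5 | (S)-1-(4-TBSO-phenyl)hex-5-en-3-ol | C=CC[C@@H](O)CCc1ccc(O[Si](C)(C)C(C)(C)C)cc1 | intermediate |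
| 6 | vinylboronic acid pinacol ester | C=CB1OC(C)(C)C(C)(C)O1 | starting material |
| 7 | (S,E)-alkenyl-Bpin | CC1(C)OB(OC1(C)C)/C=C/C[C@@H](O)CCc1ccc(O[Si](C)(C)C(C)(C)C)cc1 | intermediate |
| 8 | 2′,4′-dihydroxy-6′-methoxyacetophenone | COc1cc(O)cc(O)c1C(C)=O | starting material |
| 9 | 4-hydroxybenzaldehyde | O=Cc1ccc(O)cc1 | starting material |
| 10 | (3S,7R)-diarylallyl acetophenone (TBS-protected) | COc1cc(O)c([C@H](/C=C/C[C@@H](O)CCc2ccc(O[Si](C)(C)C(C)(C)C)cc2)c2ccc(O)cc2)c(O)c1C(C)=O | intermediate |
| 11 | epicalyxin B | COc1cc(O)c([C@H](/C=C/C[C@@H](O)CCc2ccc(O)cc2)c2ccc(O)cc2)c(O)c1C(=O)/C=C/c1ccc(O)cc1 | target |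

**Total steps:** 6. **Longest linear sequence:** 6 (1 → 2 → 3 → 5 → 7 → 10 → 11).

**Three steps most likely to fail**
1. **Step 5** (yield, C3′/C5′ regioselectivity, ee, and Bpin exchange with the biphenol). Fallback: Ir/phosphoramidite branched allylic Friedel–Crafts of **8** with 4-TBSO-cinnamyl methyl carbonate to give the 1-aryl-allyl arene, then cross-metathesis with **5** and Claisen–Schmidt, replacing the boron chemistry.
2. **Step 6** (free-phenol aldol on a hindered ortho-disubstituted ketone; flavanone formation). Fallback: reverse the order by condensing **8** with 4-MOMO-benzaldehyde first to give the chalcone, running the C7 coupling on that chalcone, and finishing with PPTS/MeOH removal of MOM and silyl groups.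
3. **Step 4** (modest yield or E/Z erosion in vinyl-Bpin cross-metathesis). Fallback: open (S)-2-(4-TBSO-phenethyl)oxirane with lithium acetylide to give the homopropargylic alcohol, then Schwartz hydrozirconation/pinacolborane to make **7**, avoiding metathesis.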